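**Plan**

- Retrosynthesis: cut the biaryl bond chroman C8–apigenin C8 (Suzuki–Miyaura), then the chromone of the chrysin-type unit at C6 back to an ester (Claisen condensation, cyclodehydration). Ring B is then cut at C8a–C8 and C5–C4a (Diels–Alder) and at C4–C4a (1,2-shift).
- Enabling feature: in ring B the pyran oxygen (on C8a) and C4 (on C4a) sit on adjacent ring carbons, and C8a lies para to the acyl-level carbon C6 and ortho to the aryl-bearing C8. O and C4 can therefore start on one spiro carbon of an oxolane, and ring B can be built around it from a 3-bromo-5-carbomethoxy-2-pyrone.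
- Forward: bromo enol ether (oxolane) and bromopyrone give ring B, and in the same operation the oxolane is enlarged to the dihydropyran ring. Then follow the chromone at C6, borylation at C8, coupling with 8-iodo-tri-O-benzylapigenin and hydrogenolysis.
- Stereochemistry: the target has no stereocentre; the stereocentres of the cycloaddition intermediates are destroyed on aromatisation.

Key step: step 5

Remark: the tri-ortho-substituted biaryl axis carries no stereodescriptor in the target, so the compound is made without control of axial configuration. Methyl pent-4-ynoate, methyl coumalate, 1-[2,4-bis(benzyloxy)-6-hydroxyphenyl]ethan-1-one and apigenin are taken as commercial.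

**Step 1**
Reactants: 1 methyl pent-4-ynoate
Product: 2 2-methylhex-5-yn-2-ol
Conditions: MeMgBr (3.3 equiv), THF, 0 °C to rt; aq. NH4Cl
Reagents that add atoms: methylmagnesium bromide, C[Mg]Br
Why: Double Grignard addition to the ester gives the tertiary alcohol, the acetylenic C–H only consuming one further equivalent of reagent.

**Step 2**
Reactants: 2 2-methylhex-5-yn-2-ol
Product: 3 6-bromo-2-methylhex-5-yn-2-ol
Conditions: NBS (1.1 equiv), AgNO3 (10 mol%), acetone, rt
Reagents that add atoms: N-bromosuccinimide, O=C1CCC(=O)N1Br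
Why: Silver-catalysed bromination of a terminal alkyne with NBS (via the silver acetylide) is general and tolerates a free tertiary alcohol.

**Step 3**
Reactants: 3 6-bromo-2-methylhex-5-yn-2-ol
Product: 4 (Z)-5-(bromomethylidene)-2,2-dimethyloxolane
Conditions: KOtBu (20 mol%), THF, 0 °C to rt; stored over K2CO3
Reagents that add atoms: none
Why: Base-mediated 5-exo-dig anti-addition of the tertiary alkoxide to the 1-bromoalkyne (nucleophilic hydroalkoxylation of a haloalkyne) puts oxygen on the internal carbon and gives the (Z)-bromo enol ether, whose geometry is of no consequence later.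

**Step 4**
Reactants: 5 methyl 2-oxo-2H-pyran-5-carboxylate (methyl coumalate)
Product: 6 methyl 3-bromo-2-oxo-2H-pyran-5-carboxylate
Conditions: Br2 (1.1 equiv), CH2Cl2, rt; then Et3N (1.2 equiv), 0 °C
Reagents that add atoms: bromine, BrBr
Why: Electrophilic bromination of a 2-pyrone (addition of bromine, then dehydrobromination) goes to C3, the only free nucleophilic position once C5 carries the ester.

**Step 5**
Reactants: 6 methyl 3-bromo-2-oxo-2H-pyran-5-carboxylate; 4 (Z)-5-(bromomethylidene)-2,2-dimethyloxolane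
Product: 9 methyl 8-bromo-2,2-dimethyl-3,4-dihydro-2H-chromene-6-carboxylate, via spiro bicyclic lactone 7 (not isolated), via spiro bromodiene 8 (not isolated)
Conditions: 4 (2 equiv), Ag2CO3 (1 equiv), 4 Å MS, toluene, 110 °C, sealed tube
Reagents that add atoms: none
Why: Proposed new method: the electron-poor pyrone 6 (C3–Br and C5 ester) should add the enol ether 4 in an inverse-electron-demand Diels–Alder reaction, the nucleophilic bromomethine carbon bonding to C6 and the oxygen-bearing carbon to C3 as in the known benzannulations of coumalates and 3-acyl-2-pyrones with enol ethers and ketene acetals, to give lactone 7, which loses CO2 by retro-[4+2] to the spiro diene 8. Abstraction of the dienylic C10 bromide of 8 by the silver salt gives a spiro arenium ion in which the oxolane CH2 migrates from the spiro carbon to the cationic neighbour, pushed by the ring oxygen and probably concerted with bromide loss because the para ester disfavours a free cation, and loss of a proton aromatises; the closest known reaction types are the quinol (dienone–phenol) rearrangement and the silver-promoted 1,2-shift of alpha-bromo ketals. Ring B is closed by the [4+2] cycloaddition (two C–C bonds, all six atoms from 6 and 4), and the dihydropyran ring arises from the five-membered oxolane by this one-carbon ring expansion, the former exocyclic carbon becoming C4a. No stereocentre survives, so the diastereomer mixtures of 7 and 8 and the alkene geometry of 4 do not matter. The step needs regioselective cycloaddition (secured by the matched polarisation of pyrone and enol ether), loss of bromide and not of the ring alkoxide (secured by the halophilic, acid-free carbonate medium), and carbon and not oxygen migration (only the carbon shift leaves an oxygen-stabilised arenium ion); a [1,5]-hydrogen shift in 8 would only exchange the roles of the two C–Br carbons and lead to the same product.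

**Step 6**
Reactants: 9 methyl 8-bromo-2,2-dimethyl-3,4-dihydro-2H-chromene-6-carboxylate; 10 1-[2,4-bis(benzyloxy)-6-hydroxyphenyl]ethan-1-one
Product: 12 5,7-bis(benzyloxy)-2-(8-bromo-2,2-dimethyl-3,4-dihydro-2H-chromen-6-yl)-4H-chromen-4-one, via 1,3-diketone 11 (not isolated)
Conditions: LiN(SiMe3)2 (3.5 equiv), THF, −78 °C to rt; aq. NH4Cl; then TsOH·H2O (0.2 equiv), toluene, 80 °C
Reagents that add atoms: none
Why: Claisen condensation of the lithium dianion of the 2-hydroxyacetophenone with the methyl ester gives diketone 11, which cyclodehydrates under mild acid to the chromone (Claisen-condensation route to flavones), with aryl bromide, chroman and benzyl ethers inert to both stages.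

**Step 7**
Reactants: 12 5,7-bis(benzyloxy)-2-(8-bromo-2,2-dimethyl-3,4-dihydro-2H-chromen-6-yl)-4H-chromen-4-one
Product: 13 5,7-bis(benzyloxy)-2-[2,2-dimethyl-8-(4,4,5,5-tetramethyl-1,3,2-dioxaborolan-2-yl)-3,4-dihydro-2H-chromen-6-yl]-4H-chromen-4-one
Conditions: B2pin2 (1.5 equiv), Pd(dppf)Cl2 (5 mol%), KOAc (3 equiv), 1,4-dioxane, 90 °C
Reagents that add atoms: bis(pinacolato)diboron, CC1(C)OB(OC1(C)C)B1OC(C)(C)C(C)(C)O1
Why: Miyaura borylation of the aryl bromide places boron on the less hindered, less protodeboronation-prone partner, and the chromone and benzyl ethers tolerate the mild acetate base.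

**Step 8**
Reactants: 14 apigenin (5,7-dihydroxy-2-(4-hydroxyphenyl)-4H-chromen-4-one)
Product: 15 5,7-bis(benzyloxy)-2-[4-(benzyloxy)phenyl]-4H-chromen-4-one
Conditions: BnBr (4.5 equiv), K2CO3 (6 equiv), DMF, 80 °C
Reagents that add atoms: benzyl bromide, BrCc1ccccc1
Why: Williamson benzylation of all three phenols, the chelated 5-OH reacting last and needing excess reagent and heat.

**Step 9**
Reactants: 15 5,7-bis(benzyloxy)-2-[4-(benzyloxy)phenyl]-4H-chromen-4-one
Product: 16 5,7-bis(benzyloxy)-2-[4-(benzyloxy)phenyl]-8-iodo-4H-chromen-4-one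
Conditions: NIS (1.1 equiv), TFA (0.3 equiv), MeCN/CH2Cl2, rt
Reagents that add atoms: N-iodosuccinimide, O=C1CCC(=O)N1I
Why: Electrophilic iodination of the phloroglucinol-type ring goes to C8 when the 5-oxygen is alkylated, as known for 5,7-dialkoxyflavones, C6 being flanked by two benzyloxy groups.

**Step 10**
Reactants: 13 the chromanyl boronate; 16 5,7-bis(benzyloxy)-2-[4-(benzyloxy)phenyl]-8-iodo-4H-chromen-4-one
Product: 17 8-{6-[5,7-bis(benzyloxy)-4-oxo-4H-chromen-2-yl]-2,2-dimethyl-3,4-dihydro-2H-chromen-8-yl}-5,7-bis(benzyloxy)-2-[4-(benzyloxy)phenyl]-4H-chromen-4-one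
Conditions: Pd(OAc)2 (5 mol%), SPhos (10 mol%), K3PO4 (3 equiv), toluene/H2O (10:1), 100 °C
Reagents that add atoms: none
Why: Suzuki–Miyaura coupling of the ortho-alkoxy arylboronate with the 8-iodoflavone, the partner assignment that works for 3′,8″-linked biflavones, with a bulky biarylphosphine to support reductive elimination at the tri-ortho-substituted axis.

**Step 11**
Reactants: 17 the penta-O-benzyl biflavone
Product: 18 8-[6-(5,7-dihydroxy-4-oxo-4H-chromen-2-yl)-2,2-dimethyl-3,4-dihydro-2H-chromen-8-yl]-5,7-dihydroxy-2-(4-hydroxyphenyl)-4H-chromen-4-one (target)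
Conditions: H2 (1 atm), 10% Pd/C, THF/MeOH (1:1), rt
Reagents that add atoms: none
Why: Hydrogenolysis of the five benzyl ethers should spare the chromone double bonds, the chroman ether and the biaryl, and it avoids the strong acids that could open the 2,2-dimethylchroman or cause a Wessely–Moser isomerisation of the 8-aryl-5,7-dihydroxyflavone.

**Compound list**

1 | methyl pent-4-ynoate | C#CCCC(=O)OC | starting material
2 | 2-methylhex-5-yn-2-ol | C#CCCC(C)(C)O | intermediate
3 | 6-bromo-2-methylhex-5-yn-2-ol | BrC#CCCC(C)(C)O | intermediate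
4 | (Z)-5-(bromomethylidene)-2,2-dimethyloxolane | Br/C=C1\OC(C)(C)CC1 | intermediate
5 | methyl 2-oxo-2H-pyran-5-carboxylate (methyl coumalate) | COC(=O)C1=COC(=O)C=C1 | starting material
6 | methyl 3-bromo-2-oxo-2H-pyran-5-carboxylate | COC(=O)C1=COC(=O)C(Br)=C1 | intermediate
7 | methyl 4,6-dibromo-5',5'-dimethyl-3-oxospiro[2-oxabicyclo[2.2.2]oct-7-ene-5,2'-oxolane]-7-carboxylate (diastereomer mixture, not isolated) | COC(=O)C1=CC2(Br)C(=O)OC1C(Br)C23CCC(C)(C)O3 | intermediate
8 | methyl 6,10-dibromo-2,2-dimethyl-1-oxaspiro[4.5]deca-6,8-diene-8-carboxylate (diastereomer mixture, not isolated) | COC(=O)C1=CC(Br)C2(CCC(C)(C)O2)C(Br)=C1 | intermediate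
9 | methyl 8-bromo-2,2-dimethyl-3,4-dihydro-2H-chromene-6-carboxylate | COC(=O)c1cc(Br)c2OC(C)(C)CCc2c1 | intermediate
10 | 1-[2,4-bis(benzyloxy)-6-hydroxyphenyl]ethan-1-one | CC(=O)c1c(O)cc(OCc2ccccc2)cc1OCc1ccccc1 | starting material
11 | 1-[2,4-bis(benzyloxy)-6-hydroxyphenyl]-3-(8-bromo-2,2-dimethyl-3,4-dihydro-2H-chromen-6-yl)propane-1,3-dione (not isolated) | O=C(CC(=O)c1c(O)cc(OCc2ccccc2)cc1OCc1ccccc1)c1cc(Br)c2OC(C)(C)CCc2c1 | intermediate
12 | 5,7-bis(benzyloxy)-2-(8-bromo-2,2-dimethyl-3,4-dihydro-2H-chromen-6-yl)-4H-chromen-4-one | O=c1cc(-c2cc(Br)c3OC(C)(C)CCc3c2)oc2cc(OCc3ccccc3)cc(OCc3ccccc3)c12 | intermediate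
13 | 5,7-bis(benzyloxy)-2-[2,2-dimethyl-8-(4,4,5,5-tetramethyl-1,3,2-dioxaborolan-2-yl)-3,4-dihydro-2H-chromen-6-yl]-4H-chromen-4-one | O=c1cc(-c2cc(B3OC(C)(C)C(C)(C)O3)c3OC(C)(C)CCc3c2)oc2cc(OCc3ccccc3)cc(OCc3ccccc3)c12 | intermediate
14 | apigenin | O=c1cc(-c2ccc(O)cc2)oc2cc(O)cc(O)c12 | starting material
15 | 5,7-bis(benzyloxy)-2-[4-(benzyloxy)phenyl]-4H-chromen-4-one | O=c1cc(-c2ccc(OCc3ccccc3)cc2)oc2cc(OCc3ccccc3)cc(OCc3ccccc3)c12 | intermediate
16 | 5,7-bis(benzyloxy)-2-[4-(benzyloxy)phenyl]-8-iodo-4H-chromen-4-one | O=c1cc(-c2ccc(OCc3ccccc3)cc2)oc2c(I)c(OCc3ccccc3)cc(OCc3ccccc3)c12 | intermediate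
17 | 8-{6-[5,7-bis(benzyloxy)-4-oxo-4H-chromen-2-yl]-2,2-dimethyl-3,4-dihydro-2H-chromen-8-yl}-5,7-bis(benzyloxy)-2-[4-(benzyloxy)phenyl]-4H-chromen-4-one | CC1(C)CCc2cc(-c3cc(=O)c4c(OCc5ccccc5)cc(OCc5ccccc5)cc4o3)cc(-c3c(OCc4ccccc4)cc(OCc4ccccc4)c4c(=O)cc(-c5ccc(OCc6ccccc6)cc5)oc34)c2O1 | intermediate
18 | 8-[6-(5,7-dihydroxy-4-oxo-4H-chromen-2-yl)-2,2-dimethyl-3,4-dihydro-2H-chromen-8-yl]-5,7-dihydroxy-2-(4-hydroxyphenyl)-4H-chromen-4-one | CC1(C)CCc2cc(-c3cc(=O)c4c(O)cc(O)cc4o3)cc(-c3c(O)cc(O)c4c(=O)cc(-c5ccc(O)cc5)oc34)c2O1 | target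

**Step count and risks**

Total step count: 11. Longest linear sequence: 8 steps (steps 1, 2, 3, 5, 6, 7, 10, 11).

Steps most likely to fail:

1. Step 5 (Proposed new method). The halogen-bearing enol ether may add too slowly to the pyrone. The spiro diene may also aromatise by loss of the ring alkoxide (ring opening), or by oxygen instead of carbon migration. Fallback with known chemistry, setting out from 6 and coming back at 9: the pyrone benzannulation is kept with a plain ketene acetal, and the five-to-six ring enlargement is done by a radical 1,2-aryl shift. Heating 6 with 1,1-diethoxyethene (toluene, 100 °C) should give, by the established pyrone/ketene acetal cycloaddition with loss of CO2 and ethanol, methyl 3-bromo-4-ethoxybenzoate F1. BBr3 (CH2Cl2, −78 to 0 °C) should free methyl 3-bromo-4-hydroxybenzoate F2. Tsuji–Trost O-alkylation with tert-butyl 2-methylbut-3-en-2-yl carbonate and Pd(PPh3)4 (THF, 0 °C) should give the tertiary allyl ether methyl 3-bromo-4-[(2-methylbut-3-en-2-yl)oxy]benzoate F3. Slow addition of Bu3SnH with AIBN (benzene, 80 °C, high dilution) generates the aryl radical, which closes 5-exo to the (2,2-dimethyl-2,3-dihydrobenzofuran-3-yl)methyl radical. At low stannane concentration this radical undergoes the neophyl 1,2-aryl shift to the 2,2-dimethylchroman-3-yl radical, so the five-membered ring is enlarged to the six-membered one, and hydrogen transfer gives methyl 2,2-dimethyl-3,4-dihydro-2H-chromene-6-carboxylate F4. Bromination ortho to the ring oxygen (Br2, NaOAc, AcOH, rt) returns 9.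

2. Step 10. Transmetalation and reductive elimination at the tri-ortho-substituted axis may be slow, so that protodeboronation of 13 and hydrodeiodination of 16 take over. Fallback setting out from 13 and 10 and coming back at 17: the biaryl bond is made to a small ketone and the apigenin chromone is built afterwards. Iodination of 10 ortho to the free hydroxyl (NIS, TFA cat., MeCN) should give 1-[4,6-bis(benzyloxy)-2-hydroxy-3-iodophenyl]ethan-1-one F5. Suzuki–Miyaura coupling with 13 (Pd(PPh3)4, K2CO3, dioxane/H2O, 90 °C) should give the biaryl ketone 1-{4,6-bis(benzyloxy)-3-[6-(5,7-bis(benzyloxy)-4-oxo-4H-chromen-2-yl)-2,2-dimethyl-3,4-dihydro-2H-chromen-8-yl]-2-hydroxyphenyl}ethan-1-one F6. Claisen–Schmidt condensation with 4-(benzyloxy)benzaldehyde (KOH, EtOH/THF, rt) should give the (E)-chalcone of F6 with 4-(benzyloxy)benzaldehyde F7. Oxidative cyclisation (I2 cat., DMSO, 120 °C) closes the second chromone and gives 17.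

3. Step 3. The alkoxide may attack bromine instead of carbon (debromination), the ring may close 6-endo, or the enol ether may hydrolyse on isolation. Fallback setting out from 2 and coming back at 4: the halogen is introduced after ring closure. Cycloisomerisation of 2 (Ag2CO3 cat., benzene, 80 °C) should give 2,2-dimethyl-5-methylideneoxolane F8. Addition of Br2 (CH2Cl2, −78 °C) gives 2-bromo-2-(bromomethyl)-5,5-dimethyloxolane F9. Dehydrobromination with Et3N (0 °C to rt) gives 4, possibly with its E isomer, which serves equally in step 5.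

**Further compounds**

F1 | step 5 | methyl 3-bromo-4-ethoxybenzoate | CCOc1ccc(C(=O)OC)cc1Br
F2 | step 5 | methyl 3-bromo-4-hydroxybenzoate | COC(=O)c1ccc(O)c(Br)c1
F3 | step 5 | methyl 3-bromo-4-[(2-methylbut-3-en-2-yl)oxy]benzoate | COC(=O)c1ccc(OC(C)(C)C=C)c(Br)c1
F4 | step 5 | methyl 2,2-dimethyl-3,4-dihydro-2H-chromene-6-carboxylate | COC(=O)c1ccc2OC(C)(C)CCc2c1
F5 | step 10 | 1-[4,6-bis(benzyloxy)-2-hydroxy-3-iodophenyl]ethan-1-one | CC(=O)c1c(O)c(I)c(OCc2ccccc2)cc1OCc1ccccc1
F6 | step 10 | 1-{4,6-bis(benzyloxy)-3-[6-(5,7-bis(benzyloxy)-4-oxo-4H-chromen-2-yl)-2,2-dimethyl-3,4-dihydro-2H-chromen-8-yl]-2-hydroxyphenyl}ethan-1-one | CC(=O)c1c(O)c(-c2cc(-c3cc(=O)c4c(OCc5ccccc5)cc(OCc5ccccc5)cc4o3)cc3CCC(C)(C)Oc23)c(OCc2ccccc2)cc1OCc1ccccc1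
F7 | step 10 | (E)-1-{4,6-bis(benzyloxy)-3-[6-(5,7-bis(benzyloxy)-4-oxo-4H-chromen-2-yl)-2,2-dimethyl-3,4-dihydro-2H-chromen-8-yl]-2-hydroxyphenyl}-3-[4-(benzyloxy)phenyl]prop-2-en-1-one | O=C(/C=C/c1ccc(OCc2ccccc2)cc1)c1c(O)c(-c2cc(-c3cc(=O)c4c(OCc5ccccc5)cc(OCc5ccccc5)cc4o3)cc3CCC(C)(C)Oc23)c(OCc2ccccc2)cc1OCc1ccccc1
F8 | step 3 | 2,2-dimethyl-5-methylideneoxolane | C=C1CCC(C)(C)O1
F9 | step 3 | 2-bromo-2-(bromomethyl)-5,5-dimethyloxolane | BrCC1(Br)CCC(C)(C)O1
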